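**Plan**
1. Ring A of the flavone (C4a, C5, C6, C7, C8, C8a) is a phloroglucinol-type ring fused through C4a=C8a to the 4-pyranone ring C (O1, C2, C3, C4). That C=C can act as the alkene of an unsaturated diazo ketone, so ring A is cut at C8a–C8, C7–C8, C5–C6 and C4a–C5 to a pyranonyl diazomethyl ketone and (triisopropylsilyloxy)ethyne; the ketene carbon becomes C5–OH and the siloxy carbon C7–O.
2. Ring C is cut at O1–C8a, C8a–C4a and C3–C4 to an aryl methyl ketone, ethyl acetate and diethyl oxalate; the ketone comes from an aryl bromide.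
3. The dihydrofuran ring is cut at its aryl-O–C2 bond (phenoxide opening of an epoxide) and at the C3–alkenyl bond (alkenylzinc addition to a salicylaldehyde); the prenyl group goes back to an allyl ether of 5-bromosalicylaldehyde.
4. Forward order: substituted benzene, then the dihydrofuran ring (steps 5–7), then ring C (steps 9–11), then ring A (step 15), then desilylation.
5. Stereochemistry: dihydrofuran C3 comes from a ligand-controlled alkenyl transfer; C2 comes from a hydroxyl-directed threo epoxidation followed by inversion in the 5-exo closure, which gives the trans (2R,3R) arrangement.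

Key step: step 15

Assumption: (−)-MIB is taken to deliver an alkenyl group to the same (Si) face of an aryl aldehyde as it delivers ethyl, so step 5 should give the (S)-carbinol; the antipodal ligand would be used otherwise.

Abbreviations: Ar = the (2R,3R)-3-(tert-butyldimethylsilyloxy)-7-(3-methylbut-2-enyl)-2-[2-(triethylsilyloxy)propan-2-yl]-2,3-dihydro-1-benzofuran-5-yl group of compound 15; TBS = tert-butyldimethylsilyl, TES = triethylsilyl, TIPS = triisopropylsilyl.

**Step 1**
Reactants: 1 5-bromo-2-hydroxybenzaldehyde; 2 allyl bromide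
Product: 3 5-bromo-2-(prop-2-enyloxy)benzaldehyde
Conditions: K2CO3, DMF, 25 °C
Reagents that add atoms: none
Why: Williamson O-alkylation of the phenoxide by an allylic bromide, under which the aldehyde is inert.

**Step 2**
Reactants: 3 5-bromo-2-(prop-2-enyloxy)benzaldehyde
Product: 4 5-bromo-2-hydroxy-3-(prop-2-enyl)benzaldehyde
Conditions: neat, 195 °C, N2
Reagents that add atoms: none
Why: Aromatic Claisen rearrangement, a [3,3]-sigmatropic shift to the only free ortho carbon (para is blocked by bromine) followed by re-aromatising tautomerisation.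

**Step 3**
Reactants: 4 5-bromo-2-hydroxy-3-(prop-2-enyl)benzaldehyde; 5 2-methylbut-2-ene
Product: 6 5-bromo-2-hydroxy-3-(3-methylbut-2-enyl)benzaldehyde
Conditions: second-generation Grubbs catalyst (H2IMes)(PCy3)Cl2Ru=CHPh (2 mol %), 5 (excess), CH2Cl2, 40 °C
Reagents that add atoms: none
Why: Olefin cross-metathesis in which excess trisubstituted alkene turns the terminal allyl group into a prenyl group with loss of propene; phenol, aldehyde and aryl bromide are tolerated by the ruthenium carbene.

**Step 4**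
Reactants: 6 5-bromo-2-hydroxy-3-(3-methylbut-2-enyl)benzaldehyde
Product: 7 5-bromo-2-(tert-butyldimethylsilyloxy)-3-(3-methylbut-2-enyl)benzaldehyde
Conditions: TBSCl, imidazole, DMF, 25 °C
Reagents that add atoms: tert-butyldimethylsilyl chloride, CC(C)(C)[Si](C)(C)Cl
Why: Silylation masks the acidic, chelating phenol before the organozinc step and gives an ether that fluoride will later cleave under the basic conditions needed for ring closure.

**Step 5**
Reactants: 7 5-bromo-2-(tert-butyldimethylsilyloxy)-3-(3-methylbut-2-enyl)benzaldehyde; 8 (2-methylprop-1-enyl)magnesium bromide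
Product: 10 (1S)-1-[5-bromo-2-(tert-butyldimethylsilyloxy)-3-(3-methylbut-2-enyl)phenyl]-3-methylbut-2-en-1-ol, via bis(2-methylprop-1-enyl)zinc 9 (not isolated)
Conditions: 8 (2.4 equiv), ZnCl2 (1.2 equiv), THF/Et2O, 0 °C; 1,4-dioxane, filtration of magnesium halide; (−)-MIB (10 mol %), toluene, −10 °C; aq. NH4Cl
Reagents that add atoms: none
Why: Amino-alcohol-catalysed enantioselective addition of a dialkenylzinc to an aryl aldehyde, in which the zinc aminoalkoxide of (−)-MIB should deliver the alkenyl group to the Si face and set the (S)-carbinol (dihydrofuran C3, R after the change in substituent ranking); removing the magnesium halide suppresses the racemic background addition.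

**Step 6**
Reactants: 10 (1S)-1-[5-bromo-2-(tert-butyldimethylsilyloxy)-3-(3-methylbut-2-enyl)phenyl]-3-methylbut-2-en-1-ol
Product: 11 (R)-[5-bromo-2-(tert-butyldimethylsilyloxy)-3-(3-methylbut-2-enyl)phenyl][(2S)-3,3-dimethyloxiran-2-yl]methanol
Conditions: Ti(OiPr)4 (0.3 equiv), t-BuOOH (1.5 equiv, decane), 4 Å sieves, CH2Cl2, −20 °C
Reagents that add atoms: tert-butyl hydroperoxide, CC(C)(C)OO
Why: Hydroxyl-directed epoxidation through a titanium alkoxide–alkylperoxide complex reaches only the allylic alcohol double bond (the prenyl alkene has no directing group), and 1,3-allylic strain with the cis methyl holds the carbinol hydrogen in the alkene plane so that oxygen should be delivered syn to the hydroxyl, giving the threo (R,S) epoxy alcohol.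

**Step 7**
Reactants: 11 (R)-[5-bromo-2-(tert-butyldimethylsilyloxy)-3-(3-methylbut-2-enyl)phenyl][(2S)-3,3-dimethyloxiran-2-yl]methanol
Product: 13 (2R,3R)-5-bromo-2-(2-hydroxypropan-2-yl)-7-(3-methylbut-2-enyl)-2,3-dihydro-1-benzofuran-3-ol, via epoxy phenol 12 (not isolated)
Conditions: Bu4NF (1.2 equiv), THF, 0 → 25 °C; aq. NH4Cl
Reagents that add atoms: none
Why: Fluoride cleaves the aryl silyl ether and the phenoxide opens the epoxide in a 5-exo-tet SN2 reaction at the secondary carbon with inversion, turning the threo epoxy alcohol into the trans (2R,3R) dihydrobenzofuranol; basic conditions disfavour 6-endo attack at the tertiary carbon.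

**Step 8**
Reactants: 13 (2R,3R)-5-bromo-2-(2-hydroxypropan-2-yl)-7-(3-methylbut-2-enyl)-2,3-dihydro-1-benzofuran-3-ol
Product: 15 (2R,3R)-5-bromo-3-(tert-butyldimethylsilyloxy)-7-(3-methylbut-2-enyl)-2-[2-(triethylsilyloxy)propan-2-yl]-2,3-dihydro-1-benzofuran, via secondary TBS ether 14 (not isolated)
Conditions: TBSOTf (1.1 equiv), 2,6-lutidine (4 equiv), CH2Cl2, −78 °C; then TESOTf (1.5 equiv), −78 → 0 °C
Reagents that add atoms: tert-butyldimethylsilyl triflate, CC(C)(C)[Si](C)(C)OS(=O)(=O)C(F)(F)F; triethylsilyl triflate, CC[Si](CC)(CC)OS(=O)(=O)C(F)(F)F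
Why: Sequential silylation with silyl triflates, in which the hindered TBS triflate should react only with the secondary benzylic alcohol at −78 °C and the smaller TES triflate then caps the tertiary alcohol on warming.

**Step 9**
Reactants: 15 aryl bromide Ar–Br; 16 N-methoxy-N-methylacetamide
Product: 18 1-Ar-ethanone, via aryllithium 17 (not isolated)
Conditions: n-BuLi (1.05 equiv), THF, −78 °C; 16 (1.5 equiv), −78 → 0 °C; aq. NH4Cl
Reagents that add atoms: none
Why: Bromine–lithium exchange followed by acylation of the aryllithium with a Weinreb amide, whose chelated tetrahedral adduct prevents over-addition; silyl ethers and the prenyl group are inert at −78 °C.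

**Step 10**
Reactants: 18 1-Ar-ethanone; 19 ethyl acetate
Product: 20 1-Ar-butane-1,3-dione
Conditions: NaH (3 equiv), 19 (8 equiv), THF, 0 → 40 °C; aq. NH4Cl
Reagents that add atoms: none
Why: Crossed Claisen condensation of the methyl ketone enolate with ethyl acetate, driven by deprotonation of the β-diketone formed.

**Step 11**
Reactants: 20 1-Ar-butane-1,3-dione; 21 diethyl oxalate
Product: 23 ethyl 6-Ar-4-oxo-4H-pyran-2-carboxylate, via triketo ester 22 (not isolated)
Conditions: LiN(SiMe3)2 (3.1 equiv), THF, −78 → −20 °C; 21 (1.3 equiv), −78 → 0 °C; AcOH; then pyridinium p-toluenesulfonate (0.2 equiv), 4 Å sieves, toluene, 60 °C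
Reagents that add atoms: none
Why: Claisen condensation of the β-diketone dianion at its terminal carbon with diethyl oxalate, then acid-catalysed cyclodehydration of the 2,4,6-triketo ester (enol oxygen onto the α-keto ester carbonyl, loss of water), the classical route to 6-substituted 4-oxopyran-2-carboxylates; the weak pyridinium acid in toluene is chosen to spare the silyl ethers.

**Step 12**
Reactants: 23 ethyl 6-Ar-4-oxo-4H-pyran-2-carboxylate
Product: 24 6-Ar-4-oxo-4H-pyran-2-carboxylic acid
Conditions: LiOH·H2O (1.3 equiv), THF/H2O 3:1, 0 °C; cold 0.5 M HCl to pH 4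
Reagents that add atoms: lithium hydroxide, [Li+].[OH-]
Why: Saponification of the activated heteroaryl ester with little more than one equivalent of LiOH at 0 °C should outpace hydroxide attack on the pyranone ring, and brief cold acidification leaves the silyl ethers intact.

**Step 13**
Reactants: 24 6-Ar-4-oxo-4H-pyran-2-carboxylic acid
Product: 26 2-diazo-1-(6-Ar-4-oxo-4H-pyran-2-yl)ethanone, via mixed carbonic anhydride 25 (not isolated)
Conditions: i-BuOCOCl (1.1 equiv), N-methylmorpholine (1.2 equiv), THF, −15 °C; then CH2N2 (2 equiv, Et2O), −15 → 0 °C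
Reagents that add atoms: diazomethane, C=[N+]=[N-]
Why: Acylation of diazomethane by a mixed carbonic anhydride (the first stage of an Arndt–Eistert sequence) gives the α-diazo ketone without releasing HCl, the departing carbonate taking up the proton; low temperature and limited diazomethane avoid dipolar addition to the pyranone.

**Step 14**
Reactants: 27 acetylene; 28 triisopropylsilyl trifluoromethanesulfonate
Product: 30 (triisopropylsilyloxy)ethyne, via lithium ethynolate 29 (not isolated)
Conditions: 27 (excess), n-BuLi (1.0 equiv), THF, −78 °C; t-BuOOLi (from t-BuOOH and LiN(SiMe3)2, THF, −78 °C), −78 → −20 °C; 28 (1.0 equiv), −78 °C; pentane, aq. NaHCO3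
Reagents that add atoms: tert-butyl hydroperoxide, CC(C)(C)OO
Why: Oxidation of a lithium acetylide with lithium tert-butyl peroxide gives the lithium ynolate, and the hard, bulky silyl triflate silylates it on oxygen, the established route to 1-siloxyalkynes applied here to the parent acetylide.

**Step 15**
Reactants: 26 2-diazo-1-(6-Ar-4-oxo-4H-pyran-2-yl)ethanone; 30 (triisopropylsilyloxy)ethyne
Product: 34 5-hydroxy-2-Ar-7-(triisopropylsilyloxy)-4H-chromen-4-one, via pyranonylketene 31 (not isolated), via siloxycyclobutenone 32 (not isolated), via dienylketene 33 (not isolated)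
Conditions: 30 (2.5 equiv), degassed ClCH2CH2Cl (0.05 M), 450 nm LEDs, 20 °C; then 80 °C in the dark
Reagents that add atoms: none
Why: Proposed new method: visible-light excitation of the diazo ketone n–π* band expels N2 and triggers a Wolff 1,2-shift of the pyranon-2-yl group (new C8a–C8 bond) to ketene 31, whose carbonyl carbon is attacked by the nucleophilic unsubstituted carbon of the siloxyalkyne in a regioselective [2+2] cycloaddition (C5–C6 and C7–C8 bonds; four-membered ring) to cyclobutenone 32. At 80 °C 32 should open reversibly by a four-electron electrocyclic reaction to dienylketene 33, which closes the six-membered ring A by a thermally allowed six-electron electrocyclisation of the ketene carbon onto pyranone C3 (the future C4a) and tautomerises to the C5 phenol, hydrogen-bonded to the C4 carbonyl. The closest known reaction type is the Danheiser benzannulation in its diazo ketone form, in which aryl, heteroaryl and alkenyl α-diazo ketones are photolysed with trialkylsiloxyalkynes to give resorcinol monosilyl ethers; new here are the 4-pyranone as the unsaturated unit, the terminal siloxyalkyne and the 450 nm light, chosen so that neither the 6-aryl-4-pyranone nor the flavone product should absorb. No stereocentre is formed, and the sp3 carbon of 32 is lost on aromatisation while dihydrofuran C2 and C3 are remote spectators. Two regiochemical demands must be met: the polarisation of the ynol ether places the siloxy carbon next to the former diazo carbon (oxygen at C7, not C6), and the electrocyclisation can only engage C3–H of the pyranone because the other neighbour of the ketene-bearing carbon is the ring oxygen; excess alkyne and dilution suppress ketene dimerisation and acylation of the product phenol.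

**Step 16**
Reactants: 34 5-hydroxy-2-Ar-7-(triisopropylsilyloxy)-4H-chromen-4-one
Product: 35 5,7-dihydroxy-2-[(2R,3R)-3-hydroxy-2-(2-hydroxypropan-2-yl)-7-(3-methylbut-2-enyl)-2,3-dihydro-1-benzofuran-5-yl]-4H-chromen-4-one
Conditions: Bu4NF (5 equiv), AcOH (5 equiv), THF, 0 → 40 °C
Reagents that add atoms: none
Why: Fluoride-mediated cleavage of the aryl TIPS ether, the secondary TBS ether and the tertiary TES ether, with acetic acid buffering the medium so that the acid-sensitive benzylic alcohol and the phenols are not exposed to strong base or acid; no stereocentre is touched.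

**Compound list**
1 | 5-bromo-2-hydroxybenzaldehyde | O=Cc1cc(Br)ccc1O | starting material
2 | allyl bromide | C=CCBr | starting material
3 | 5-bromo-2-(prop-2-enyloxy)benzaldehyde | C=CCOc1ccc(Br)cc1C=O | intermediate
4 | 5-bromo-2-hydroxy-3-(prop-2-enyl)benzaldehyde | C=CCc1cc(Br)cc(C=O)c1O | intermediate
5 | 2-methylbut-2-ene | CC=C(C)C | starting material
6 | 5-bromo-2-hydroxy-3-(3-methylbut-2-enyl)benzaldehyde | CC(C)=CCc1cc(Br)cc(C=O)c1O | intermediate
7 | 5-bromo-2-(tert-butyldimethylsilyloxy)-3-(3-methylbut-2-enyl)benzaldehyde | CC(C)=CCc1cc(Br)cc(C=O)c1O[Si](C)(C)C(C)(C)C | intermediate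
8 | (2-methylprop-1-enyl)magnesium bromide | CC(C)=C[Mg]Br | starting material
9 | bis(2-methylprop-1-enyl)zinc | CC(C)=C[Zn]C=C(C)C | intermediate
10 | (1S)-1-[5-bromo-2-(tert-butyldimethylsilyloxy)-3-(3-methylbut-2-enyl)phenyl]-3-methylbut-2-en-1-ol | CC(C)=CCc1cc(Br)cc([C@@H](O)C=C(C)C)c1O[Si](C)(C)C(C)(C)C | intermediate
11 | (R)-[5-bromo-2-(tert-butyldimethylsilyloxy)-3-(3-methylbut-2-enyl)phenyl][(2S)-3,3-dimethyloxiran-2-yl]methanol | CC(C)=CCc1cc(Br)cc([C@@H](O)[C@@H]2OC2(C)C)c1O[Si](C)(C)C(C)(C)C | intermediate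
12 | 4-bromo-2-{(R)-[(2S)-3,3-dimethyloxiran-2-yl](hydroxy)methyl}-6-(3-methylbut-2-enyl)phenol (present as its tetrabutylammonium phenoxide) | CC(C)=CCc1cc(Br)cc([C@@H](O)[C@@H]2OC2(C)C)c1O | intermediate
13 | (2R,3R)-5-bromo-2-(2-hydroxypropan-2-yl)-7-(3-methylbut-2-enyl)-2,3-dihydro-1-benzofuran-3-ol | CC(C)=CCc1cc(Br)cc2c1O[C@@H](C(C)(C)O)[C@@H]2O | intermediate
14 | 2-[(2R,3R)-5-bromo-3-(tert-butyldimethylsilyloxy)-7-(3-methylbut-2-enyl)-2,3-dihydro-1-benzofuran-2-yl]propan-2-ol | CC(C)=CCc1cc(Br)cc2c1O[C@@H](C(C)(C)O)[C@@H]2O[Si](C)(C)C(C)(C)C | intermediate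
15 | (2R,3R)-5-bromo-3-(tert-butyldimethylsilyloxy)-7-(3-methylbut-2-enyl)-2-[2-(triethylsilyloxy)propan-2-yl]-2,3-dihydro-1-benzofuran (Ar–Br) | CC(C)=CCc1cc(Br)cc2c1O[C@@H](C(C)(C)O[Si](CC)(CC)CC)[C@@H]2O[Si](C)(C)C(C)(C)C | intermediate
16 | N-methoxy-N-methylacetamide | CC(=O)N(C)OC | starting material
17 | aryllithium Ar–Li | CC(C)=CCc1cc([Li])cc2c1O[C@@H](C(C)(C)O[Si](CC)(CC)CC)[C@@H]2O[Si](C)(C)C(C)(C)C | intermediate
18 | 1-Ar-ethanone | CC(C)=CCc1cc(C(C)=O)cc2c1O[C@@H](C(C)(C)O[Si](CC)(CC)CC)[C@@H]2O[Si](C)(C)C(C)(C)C | intermediate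
19 | ethyl acetate | CCOC(C)=O | starting material
20 | 1-Ar-butane-1,3-dione | CC(C)=CCc1cc(C(=O)CC(C)=O)cc2c1O[C@@H](C(C)(C)O[Si](CC)(CC)CC)[C@@H]2O[Si](C)(C)C(C)(C)C | intermediate
21 | diethyl oxalate | CCOC(=O)C(=O)OCC | starting material
22 | ethyl 6-Ar-2,4,6-trioxohexanoate | CC(C)=CCc1cc(C(=O)CC(=O)CC(=O)C(=O)OCC)cc2c1O[C@@H](C(C)(C)O[Si](CC)(CC)CC)[C@@H]2O[Si](C)(C)C(C)(C)C | intermediate
23 | ethyl 6-Ar-4-oxo-4H-pyran-2-carboxylate | CC(C)=CCc1cc(-c3cc(=O)cc(C(=O)OCC)o3)cc2c1O[C@@H](C(C)(C)O[Si](CC)(CC)CC)[C@@H]2O[Si](C)(C)C(C)(C)C | intermediate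
24 | 6-Ar-4-oxo-4H-pyran-2-carboxylic acid | CC(C)=CCc1cc(-c3cc(=O)cc(C(=O)O)o3)cc2c1O[C@@H](C(C)(C)O[Si](CC)(CC)CC)[C@@H]2O[Si](C)(C)C(C)(C)C | intermediate
25 | 6-Ar-4-oxo-4H-pyran-2-carboxylic isobutyl carbonic anhydride | CC(C)=CCc1cc(-c3cc(=O)cc(C(=O)OC(=O)OCC(C)C)o3)cc2c1O[C@@H](C(C)(C)O[Si](CC)(CC)CC)[C@@H]2O[Si](C)(C)C(C)(C)C | intermediate
26 | 2-diazo-1-(6-Ar-4-oxo-4H-pyran-2-yl)ethanone | CC(C)=CCc1cc(-c3cc(=O)cc(C(=O)C=[N+]=[N-])o3)cc2c1O[C@@H](C(C)(C)O[Si](CC)(CC)CC)[C@@H]2O[Si](C)(C)C(C)(C)C | intermediate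
27 | acetylene | C#C | starting material
28 | triisopropylsilyl trifluoromethanesulfonate | CC(C)[Si](C(C)C)(C(C)C)OS(=O)(=O)C(F)(F)F | starting material
29 | lithium ethynolate | [Li+].[O-]C#C | intermediate
30 | (triisopropylsilyloxy)ethyne | C#CO[Si](C(C)C)(C(C)C)C(C)C | intermediate
31 | 2-(6-Ar-4-oxo-4H-pyran-2-yl)ethen-1-one (pyranonylketene) | CC(C)=CCc1cc(-c3cc(=O)cc(C=C=O)o3)cc2c1O[C@@H](C(C)(C)O[Si](CC)(CC)CC)[C@@H]2O[Si](C)(C)C(C)(C)C | intermediate
32 | 4-(6-Ar-4-oxo-4H-pyran-2-yl)-3-(triisopropylsilyloxy)cyclobut-2-en-1-one (both C4 epimers) | CC(C)=CCc1cc(-c3cc(=O)cc(C4C(=O)C=C4O[Si](C(C)C)(C(C)C)C(C)C)o3)cc2c1O[C@@H](C(C)(C)O[Si](CC)(CC)CC)[C@@H]2O[Si](C)(C)C(C)(C)C | intermediate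
33 | (3E)-4-(6-Ar-4-oxo-4H-pyran-2-yl)-3-(triisopropylsilyloxy)buta-1,3-dien-1-one (dienylketene) | CC(C)=CCc1cc(-c3cc(=O)cc(/C=C(O[Si](C(C)C)(C(C)C)C(C)C)\C=C=O)o3)cc2c1O[C@@H](C(C)(C)O[Si](CC)(CC)CC)[C@@H]2O[Si](C)(C)C(C)(C)C | intermediate
34 | 5-hydroxy-2-Ar-7-(triisopropylsilyloxy)-4H-chromen-4-one | CC(C)=CCc1cc(-c3cc(=O)c4c(O)cc(O[Si](C(C)C)(C(C)C)C(C)C)cc4o3)cc2c1O[C@@H](C(C)(C)O[Si](CC)(CC)CC)[C@@H]2O[Si](C)(C)C(C)(C)C | intermediate
35 | 5,7-dihydroxy-2-[(2R,3R)-3-hydroxy-2-(2-hydroxypropan-2-yl)-7-(3-methylbut-2-enyl)-2,3-dihydro-1-benzofuran-5-yl]-4H-chromen-4-one | CC(C)=CCc1cc(-c2cc(=O)c3c(O)cc(O)cc3o2)cc2c1O[C@@H](C(C)(C)O)[C@@H]2O | target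

**Summary**
Total step count: 16. Longest linear sequence: 15 steps (steps 1–13, 15 and 16, from 5-bromo-2-hydroxybenzaldehyde); step 14 is a one-step side branch.

**Steps most likely to fail**

Step 15. The ketene may be diverted by dimerisation, by acylation of the product phenol or by competing photochemistry of the pyranone, or the six-electron closure onto the electron-poor pyranone carbon may stall at the cyclobutenone. The fallback is the Baker–Venkataraman flavone synthesis, in which ring A is bought instead of built; it sets out from 15 and rejoins the route at 34. Bromine–lithium exchange on 15 (n-BuLi, THF, −78 °C) and CO2 should give (2R,3R)-3-(tert-butyldimethylsilyloxy)-7-(3-methylbut-2-enyl)-2-[2-(triethylsilyloxy)propan-2-yl]-2,3-dihydro-1-benzofuran-5-carboxylic acid F1. 2,4,6-Trihydroxyacetophenone is silylated at its non-chelated 4-hydroxyl (i-Pr3SiCl, imidazole) to 1-[2,6-dihydroxy-4-(triisopropylsilyloxy)phenyl]ethanone F2. Carbodiimide coupling (EDC, DMAP) of F1 with one of the two equivalent phenols of F2 gives 2-acetyl-3-hydroxy-5-(triisopropylsilyloxy)phenyl Ar-carboxylate F3. LiN(SiMe3)2 then induces the acyl shift to 1-Ar-3-[2,6-dihydroxy-4-(triisopropylsilyloxy)phenyl]propane-1,3-dione F4, and cyclodehydration with catalytic pyridinium p-toluenesulfonate in toluene closes ring C to 34.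

Step 14. Lithium acetylide may disproportionate before it is oxidised, and the unhindered parent ynolate may be silylated at carbon (giving the silylketene) instead of at oxygen. The fallback is an elimination, the classical way to alkynyl ethers; it sets out from 28 and rejoins the route at 30. Bromoacetaldehyde, freed from its diethyl acetal, is converted with 28 and i-Pr2NEt into (2-bromoethenyloxy)triisopropylsilane F5 (E/Z mixture). LiN(i-Pr)2 (2 equiv, THF, −78 °C) then removes HBr and lithiates the alkyne, which gives 30 on protonation.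

Step 5. Enantioselectivity may be eroded by a halide-promoted racemic background addition, or alkenyl transfer to the hindered ortho-silyloxy aldehyde may be slow. The fallback is reagent-controlled ketone reduction; it sets out from 7 and rejoins the route at 10. Direct addition of 8 (THF, −78 °C) gives racemic 1-[5-bromo-2-(tert-butyldimethylsilyloxy)-3-(3-methylbut-2-enyl)phenyl]-3-methylbut-2-en-1-ol F6. MnO2 oxidises it to 1-[5-bromo-2-(tert-butyldimethylsilyloxy)-3-(3-methylbut-2-enyl)phenyl]-3-methylbut-2-en-1-one F7. Corey–Bakshi–Shibata reduction ((R)-Me-CBS oxazaborolidine, catecholborane, toluene, −78 °C, with the ortho-disubstituted aryl group acting as the larger substituent) should then return (S)-10.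

**Further compounds**
F1 | step 15 | (2R,3R)-3-(tert-butyldimethylsilyloxy)-7-(3-methylbut-2-enyl)-2-[2-(triethylsilyloxy)propan-2-yl]-2,3-dihydro-1-benzofuran-5-carboxylic acid | CC(C)=CCc1cc(C(=O)O)cc2c1O[C@@H](C(C)(C)O[Si](CC)(CC)CC)[C@@H]2O[Si](C)(C)C(C)(C)C
F2 | step 15 | 1-[2,6-dihydroxy-4-(triisopropylsilyloxy)phenyl]ethanone | CC(=O)c1c(O)cc(O[Si](C(C)C)(C(C)C)C(C)C)cc1O
F3 | step 15 | 2-acetyl-3-hydroxy-5-(triisopropylsilyloxy)phenyl Ar-carboxylate | CC(C)=CCc1cc(C(=O)Oc3cc(O[Si](C(C)C)(C(C)C)C(C)C)cc(O)c3C(C)=O)cc2c1O[C@@H](C(C)(C)O[Si](CC)(CC)CC)[C@@H]2O[Si](C)(C)C(C)(C)C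
F4 | step 15 | 1-Ar-3-[2,6-dihydroxy-4-(triisopropylsilyloxy)phenyl]propane-1,3-dione | CC(C)=CCc1cc(C(=O)CC(=O)c3c(O)cc(O[Si](C(C)C)(C(C)C)C(C)C)cc3O)cc2c1O[C@@H](C(C)(C)O[Si](CC)(CC)CC)[C@@H]2O[Si](C)(C)C(C)(C)C
F5 | step 14 | (2-bromoethenyloxy)triisopropylsilane (E/Z mixture) | BrC=CO[Si](C(C)C)(C(C)C)C(C)C
F6 | step 5 | racemic 1-[5-bromo-2-(tert-butyldimethylsilyloxy)-3-(3-methylbut-2-enyl)phenyl]-3-methylbut-2-en-1-ol | CC(C)=CCc1cc(Br)cc(C(O)C=C(C)C)c1O[Si](C)(C)C(C)(C)C
F7 | step 5 | 1-[5-bromo-2-(tert-butyldimethylsilyloxy)-3-(3-methylbut-2-enyl)phenyl]-3-methylbut-2-en-1-one | CC(C)=CCc1cc(Br)cc(C(=O)C=C(C)C)c1O[Si](C)(C)C(C)(C)C
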